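**Plan**

- Retrosynthesis: (1) the seven O‑methyl ethers; (2) the bond from C‑7 of the ring‑B dihydrobenzofuran to the anisyl‑bearing alkene carbon of the seven‑membered ring, giving a diaryl alkyne; (3) the aryl–alkyne bond; (4) in each dihydrobenzofuran the O‑1–C‑7a and C‑2–C‑3 bonds, giving 4‑methoxybenzaldehyde and a diarylmethane with an ortho p‑tolylsulfinyl group; (5) the two benzyl–aryl bonds.
- Forward: two sulfinyl arenes (rings A and B) → Negishi union at the CH2 between rings A and B → ring‑A dihydrobenzofuran → sulfinyl‑directed benzylation of ring B → ring‑B dihydrobenzofuran (key) → Sonogashira coupling → gold‑catalysed 7‑endo‑dig closure of the seven‑membered ring → demethylation.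
- Stereochemistry: the sulfur stereocentres come from (−)‑ and (+)‑menthyl p‑toluenesulfinate (Andersen synthesis). Each sulfinyl group sets the adjacent benzylic C‑3 by 1,4‑induction and is expelled in the same flask; each C‑2 follows as trans.
- Enabling feature: in ring B the ether carbon C‑7a (bearing O‑1) is ortho to C‑3a, which carries the doubly benzylic C‑3. A sulfinyl group on C‑7a can hold the C‑3 carbanion in a six‑membered lithium chelate and is then the leaving group for ipso attack of the alkoxide through a five‑membered transition state. Ring A has the same 1,2‑relationship.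

Key step: step 7

Assumption: the sense of 1,4‑induction is taken from the chelate model (lithium bridging the carbanion carbon and the sulfinyl oxygen, the aldehyde entering on the lithium‑bearing face, anti to the p‑tolyl group). The sulfur configurations drawn follow from this model; should the sense prove opposite, the two menthyl sulfinates are exchanged between steps 2 and 3 with no other change.

**Step 1**
Reactants: 1 1‑bromo‑3‑chloro‑5‑methoxybenzene; 2 iodomethane
Product: 4 1‑bromo‑3‑chloro‑5‑methoxy‑2‑methylbenzene, via aryllithium 3 (not isolated)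
Conditions: LiN(i‑Pr)2 (LDA), THF, −78 °C; then MeI, −78 → 0 °C
Reagents that add atoms: iodomethane (2), CI
Why: LDA should remove the ring proton flanked by bromine and chlorine (the most acidic position), and the aryllithium is methylated by SN2 on MeI (directed ortho‑metalation/alkylation).

**Step 2**
Reactants: 4 1‑bromo‑3‑chloro‑5‑methoxy‑2‑methylbenzene; 5 (1R,2S,5R)‑menthyl (S)‑4‑methylbenzenesulfinate
Product: 7 (S)‑1‑chloro‑5‑methoxy‑2‑methyl‑3‑(4‑methylbenzenesulfinyl)benzene, via arylmagnesium chloride 6 (not isolated)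
Conditions: i‑PrMgCl·LiCl, THF, 0 → 25 °C; then 5, THF, −40 → 0 °C
Reagents that add atoms: (1R,2S,5R)‑menthyl (S)‑4‑methylbenzenesulfinate (5), Cc1ccc(cc1)[S@@](=O)O[C@@H]1C[C@H](C)CC[C@H]1C(C)C
Why: Br/Mg exchange touches only the bromide, and the Andersen sulfoxide synthesis replaces menthoxide at sulfur with inversion, so the sulfur stereocentre should be obtained as the single (S) enantiomer.

**Step 3**
Reactants: 8 1,3‑dibromo‑5‑methoxybenzene; 9 (1S,2R,5S)‑menthyl (R)‑4‑methylbenzenesulfinate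
Product: 11 (R)‑1‑bromo‑3‑methoxy‑5‑(4‑methylbenzenesulfinyl)benzene, via arylmagnesium chloride 10 (not isolated)
Conditions: i‑PrMgCl·LiCl (1.0 equiv), THF, −15 → 0 °C; then 9, THF, −40 → 0 °C
Reagents that add atoms: (1S,2R,5S)‑menthyl (R)‑4‑methylbenzenesulfinate (9), Cc1ccc(cc1)[S@](=O)O[C@H]1C[C@@H](C)CC[C@@H]1C(C)C
Why: Mono Br/Mg exchange should stop after the first bromide because the arylmagnesium deactivates the second, and the Andersen synthesis with the enantiomeric sulfinate gives the (R)‑sulfoxide with inversion at sulfur.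

**Step 4**
Reactants: 7 (S)‑1‑chloro‑5‑methoxy‑2‑methyl‑3‑(4‑methylbenzenesulfinyl)benzene; 11 (R)‑1‑bromo‑3‑methoxy‑5‑(4‑methylbenzenesulfinyl)benzene
Product: 14 1‑chloro‑5‑methoxy‑2‑{3‑methoxy‑5‑[(R)‑4‑methylbenzenesulfinyl]benzyl}‑3‑[(S)‑4‑methylbenzenesulfinyl]benzene, via benzyllithium 12 (not isolated), via benzylzinc chloride 13 (not isolated)
Conditions: 7, LDA, THF, −78 °C; ZnCl2, −78 → 0 °C; then 11, Pd(PPh3)4 (5 mol %), THF, 50 °C
Reagents that add atoms: none
Why: Sulfinyl‑assisted lateral lithiation of the ortho methyl group, transmetalation to zinc and Negishi coupling with the aryl bromide should join rings A and B; the aryl chloride and both sulfinyl groups are inert to Pd(PPh3)4 here, and the organozinc is too weakly basic to deprotonate the product CH2.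

**Step 5**
Reactants: 14 the bis‑sulfinyl diarylmethane; 15 4‑methoxybenzaldehyde
Product: 18 (2S,3S)‑4‑chloro‑6‑methoxy‑2‑(4‑methoxyphenyl)‑3‑{3‑methoxy‑5‑[(R)‑4‑methylbenzenesulfinyl]phenyl}‑2,3‑dihydrobenzofuran, via diarylmethyllithium 16 (not isolated), via lithium aldolate 17 (not isolated)
Conditions: LDA (1.05 equiv), THF, −78 °C; 15, −78 °C; then DMPU, −78 → 40 °C
Reagents that add atoms: 4‑methoxybenzaldehyde (15), COc1ccc(C=O)cc1
Why: Proposed new method: the diarylmethane CH2 is lithiated in a six‑membered chelate with the ring‑A sulfinyl oxygen, the carbanion adds to the aldehyde on the lithium face (the (S)‑sulfur sets C‑3 as S by 1,4‑induction), and the alkoxide then displaces p‑toluenesulfenate from the sulfinyl‑bearing carbon by 5‑exo ipso addition–elimination, the reversible aldol and faster closure of the anti aldolate giving the trans ring (a cis epimer would be equilibrated with catalytic TFA); the ring‑B sulfinyl group is meta to the tether and the chloride is a far poorer leaving group on this unactivated ring; the closest known reaction types are the 1,4‑induced additions of ortho‑sulfinyl benzyl carbanions to aldehydes and imines and the ipso displacement of aryl sulfinyl groups by tethered nitrogen anions to give indolines.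

**Step 6**
Reactants: 18 the ring‑A dihydrobenzofuran sulfoxide; 19 3,5‑dimethoxybenzyl bromide
Product: 22 (2S,3S)‑4‑chloro‑3‑{4‑(3,5‑dimethoxybenzyl)‑3‑methoxy‑5‑[(R)‑4‑methylbenzenesulfinyl]phenyl}‑6‑methoxy‑2‑(4‑methoxyphenyl)‑2,3‑dihydrobenzofuran, via arylmagnesium chloride 20 (not isolated), via arylzinc chloride 21 (not isolated)
Conditions: TMPMgCl·LiCl (TMP = 2,2,6,6‑tetramethylpiperidide), THF, −30 °C; ZnCl2; then 19, Pd(PPh3)4 (5 mol %), 25 → 50 °C
Reagents that add atoms: 3,5‑dimethoxybenzyl bromide (19), COc1cc(CBr)cc(OC)c1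
Why: Sulfinyl‑directed ortho‑magnesiation should occur at the ring‑B position flanked by the sulfinyl and methoxy groups, and Negishi benzylation of the derived arylzinc installs the CH2Ar unit without deprotonating the acidic product CH2.

**Step 7**
Reactants: 22 the benzylated ring‑B sulfoxide; 15 4‑methoxybenzaldehyde
Product: 25 (2R,3R)‑6‑[(2S,3S)‑4‑chloro‑6‑methoxy‑2‑(4‑methoxyphenyl)‑2,3‑dihydrobenzofuran‑3‑yl]‑3‑(3,5‑dimethoxyphenyl)‑4‑methoxy‑2‑(4‑methoxyphenyl)‑2,3‑dihydrobenzofuran, via diarylmethyllithium 23 (not isolated), via lithium aldolate 24 (not isolated)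
Conditions: LDA (1.05 equiv), THF, −78 °C; 15, −78 °C; then DMPU, −78 → 40 °C
Reagents that add atoms: 4‑methoxybenzaldehyde (15), COc1ccc(C=O)cc1
Why: Proposed new method: LDA removes a proton of the doubly benzylic CH2 on ring B, held by the ortho sulfinyl group in a lithium chelate (carbanion carbon–Li–O=S); the carbanion adds to 4‑methoxybenzaldehyde on the lithium‑bearing face, and the lithium alkoxide 24 attacks the sulfinyl‑bearing ring carbon through a Meisenheimer‑type σ‑complex that expels p‑toluenesulfenate, so C‑2–C‑3 and O‑1–C‑7a form in one flask and the auxiliary leaves without trace. The closest known reaction types are the 1,4‑induced additions of ortho‑sulfinyl benzyl carbanions to aldehydes and imines, the ipso displacement of aryl sulfinyl groups by tethered nitrogen anions that gives indolines, and alkoxide SNAr on ortho‑fluoro and ortho‑sulfonyl arenes. The one ring closed is the dihydrofuran ring, by 5‑exo‑trig ipso attack on an aromatic carbon. C‑3 (R) is set by the (R)‑sulfur through the chelate; C‑2 (R) follows as trans because the aldol is reversible on warming and the anti aldolate closes faster, and a cis epimer would converge on trans by reversible acid ionisation of the p‑methoxybenzylic C–O bond. The step needs deprotonation at the ring‑B CH2 and not at C‑3 of the existing dihydrobenzofuran (where an anion would open the ring), which the chelate and the much higher acidity of the diarylmethane secure; it also needs attack of the alkoxide at carbon and not at sulfur, which the five‑membered transition state and the sulfenate leaving group favour.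

**Step 8**
Reactants: 25 the bis‑dihydrobenzofuran aryl chloride; 26 1‑ethynyl‑4‑methoxybenzene
Product: 27 (2R,3R)‑3‑(3,5‑dimethoxyphenyl)‑4‑methoxy‑6‑{(2S,3S)‑6‑methoxy‑2‑(4‑methoxyphenyl)‑4‑[(4‑methoxyphenyl)ethynyl]‑2,3‑dihydrobenzofuran‑3‑yl}‑2‑(4‑methoxyphenyl)‑2,3‑dihydrobenzofuran
Conditions: Pd(MeCN)2Cl2 (3 mol %), XPhos (9 mol %), Cs2CO3, MeCN, 85 °C
Reagents that add atoms: 1‑ethynyl‑4‑methoxybenzene (26), COc1ccc(C#C)cc1
Why: Copper‑free Sonogashira coupling of an aryl chloride with a bulky biarylphosphine ligand should replace the chloride (meta to both ring oxygens, one ortho substituent) by the alkyne; the carbonate base touches no stereocentre.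

**Step 9**
Reactants: 27 the diaryl alkyne
Product: 28 hepta‑O‑methyl ether of the target
Conditions: [(2‑biphenylyl)(t‑Bu)2P]Au(NCMe)SbF6 (5 mol %), CH2Cl2, 25 °C
Reagents that add atoms: none
Why: Cationic gold activates the alkyne with positive charge on the anisyl‑bearing carbon, and C‑7 of the ring‑B dihydrobenzofuran (ortho to the tied‑back furan oxygen, para to OMe; C‑5 is shielded by the in‑plane methyl of the 4‑methoxy group) attacks it in a 7‑endo‑dig hydroarylation, protodeauration giving the ring alkene.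

**Step 10**
Reactants: 28 hepta‑O‑methyl ether of the target
Product: 29 the target heptaphenol
Conditions: BBr3 (excess), CH2Cl2, −78 → 25 °C; then MeOH, aqueous work‑up
Reagents that add atoms: none
Why: BBr3 should cleave all seven aryl methyl ethers by bromide attack on the O‑methyl of the borane adducts; the trans dihydrobenzofurans are the thermodynamic isomers, so the Lewis acid should not change the configuration.

**Compound list**

1 | 1‑bromo‑3‑chloro‑5‑methoxybenzene | COc1cc(Cl)cc(Br)c1 | starting material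
2 | iodomethane | CI | starting material
3 | (2‑bromo‑6‑chloro‑4‑methoxyphenyl)lithium | COc1cc(Cl)c([Li])c(Br)c1 | intermediate (not isolated)
4 | 1‑bromo‑3‑chloro‑5‑methoxy‑2‑methylbenzene | COc1cc(Cl)c(C)c(Br)c1 | intermediate
5 | (1R,2S,5R)‑menthyl (S)‑4‑methylbenzenesulfinate | Cc1ccc(cc1)[S@@](=O)O[C@@H]1C[C@H](C)CC[C@H]1C(C)C | starting material
6 | (3‑chloro‑5‑methoxy‑2‑methylphenyl)magnesium chloride | COc1cc(Cl)c(C)c([Mg]Cl)c1 | intermediate (not isolated)
7 | (S)‑1‑chloro‑5‑methoxy‑2‑methyl‑3‑(4‑methylbenzenesulfinyl)benzene | COc1cc(Cl)c(C)c(c1)[S@@](=O)c1ccc(C)cc1 | intermediate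
8 | 1,3‑dibromo‑5‑methoxybenzene | COc1cc(Br)cc(Br)c1 | starting material
9 | (1S,2R,5S)‑menthyl (R)‑4‑methylbenzenesulfinate | Cc1ccc(cc1)[S@](=O)O[C@H]1C[C@@H](C)CC[C@@H]1C(C)C | starting material
10 | (3‑bromo‑5‑methoxyphenyl)magnesium chloride | COc1cc(Br)cc([Mg]Cl)c1 | intermediate (not isolated)
11 | (R)‑1‑bromo‑3‑methoxy‑5‑(4‑methylbenzenesulfinyl)benzene | COc1cc(Br)cc(c1)[S@](=O)c1ccc(C)cc1 | intermediate
12 | benzyllithium of 7 | COc1cc(Cl)c(C[Li])c(c1)[S@@](=O)c1ccc(C)cc1 | intermediate (not isolated)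
13 | benzylzinc chloride of 7 | COc1cc(Cl)c(C[Zn]Cl)c(c1)[S@@](=O)c1ccc(C)cc1 | intermediate (not isolated)
14 | 1‑chloro‑5‑methoxy‑2‑{3‑methoxy‑5‑[(R)‑4‑methylbenzenesulfinyl]benzyl}‑3‑[(S)‑4‑methylbenzenesulfinyl]benzene | COc1cc(Cl)c(Cc2cc(OC)cc(c2)[S@](=O)c2ccc(C)cc2)c(c1)[S@@](=O)c1ccc(C)cc1 | intermediate
15 | 4‑methoxybenzaldehyde | COc1ccc(C=O)cc1 | starting material
16 | diarylmethyllithium of 14 | COc1cc(Cl)c(C([Li])c2cc(OC)cc(c2)[S@](=O)c2ccc(C)cc2)c(c1)[S@@](=O)c1ccc(C)cc1 | intermediate (not isolated)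
17 | lithium aldolate from 16 and 15 (centres as in 18) | [Li]O[C@H](c1ccc(OC)cc1)[C@H](c1c(Cl)cc(OC)cc1[S@@](=O)c1ccc(C)cc1)c1cc(OC)cc(c1)[S@](=O)c1ccc(C)cc1 | intermediate (not isolated)
18 | (2S,3S)‑4‑chloro‑6‑methoxy‑2‑(4‑methoxyphenyl)‑3‑{3‑methoxy‑5‑[(R)‑4‑methylbenzenesulfinyl]phenyl}‑2,3‑dihydrobenzofuran | COc1cc(Cl)c2c(c1)O[C@H](c1ccc(OC)cc1)[C@H]2c1cc(OC)cc(c1)[S@](=O)c1ccc(C)cc1 | intermediate
19 | 3,5‑dimethoxybenzyl bromide | COc1cc(CBr)cc(OC)c1 | starting material
20 | ring‑B arylmagnesium chloride of 18 | COc1cc(Cl)c2c(c1)O[C@H](c1ccc(OC)cc1)[C@H]2c1cc(OC)c([Mg]Cl)c(c1)[S@](=O)c1ccc(C)cc1 | intermediate (not isolated)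
21 | ring‑B arylzinc chloride of 18 | COc1cc(Cl)c2c(c1)O[C@H](c1ccc(OC)cc1)[C@H]2c1cc(OC)c([Zn]Cl)c(c1)[S@](=O)c1ccc(C)cc1 | intermediate (not isolated)
22 | (2S,3S)‑4‑chloro‑3‑{4‑(3,5‑dimethoxybenzyl)‑3‑methoxy‑5‑[(R)‑4‑methylbenzenesulfinyl]phenyl}‑6‑methoxy‑2‑(4‑methoxyphenyl)‑2,3‑dihydrobenzofuran | COc1cc(Cl)c2c(c1)O[C@H](c1ccc(OC)cc1)[C@H]2c1cc(OC)c(Cc2cc(OC)cc(OC)c2)c(c1)[S@](=O)c1ccc(C)cc1 | intermediate
23 | diarylmethyllithium of 22 | COc1cc(Cl)c2c(c1)O[C@H](c1ccc(OC)cc1)[C@H]2c1cc(OC)c(C([Li])c2cc(OC)cc(OC)c2)c(c1)[S@](=O)c1ccc(C)cc1 | intermediate (not isolated)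
24 | lithium aldolate from 23 and 15 (centres as in 25) | COc1cc(Cl)c2c(c1)O[C@H](c1ccc(OC)cc1)[C@H]2c1cc(OC)c([C@H]([C@@H](O[Li])c2ccc(OC)cc2)c2cc(OC)cc(OC)c2)c(c1)[S@](=O)c1ccc(C)cc1 | intermediate (not isolated)
25 | (2R,3R)‑6‑[(2S,3S)‑4‑chloro‑6‑methoxy‑2‑(4‑methoxyphenyl)‑2,3‑dihydrobenzofuran‑3‑yl]‑3‑(3,5‑dimethoxyphenyl)‑4‑methoxy‑2‑(4‑methoxyphenyl)‑2,3‑dihydrobenzofuran | COc1cc(Cl)c2c(c1)O[C@H](c1ccc(OC)cc1)[C@H]2c1cc(OC)c2c(c1)O[C@@H](c1ccc(OC)cc1)[C@@H]2c1cc(OC)cc(OC)c1 | intermediate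
26 | 1‑ethynyl‑4‑methoxybenzene | COc1ccc(C#C)cc1 | starting material
27 | the 4‑[(4‑methoxyphenyl)ethynyl] analogue of 25 | COc1cc(C#Cc3ccc(OC)cc3)c2c(c1)O[C@H](c1ccc(OC)cc1)[C@H]2c1cc(OC)c2c(c1)O[C@@H](c1ccc(OC)cc1)[C@@H]2c1cc(OC)cc(OC)c1 | intermediate
28 | hepta‑O‑methyl ether of the target | COc1ccc(C2=Cc3cc(OC)cc4c3[C@H](c3cc(OC)c5c(c32)O[C@@H](c2ccc(OC)cc2)[C@@H]5c2cc(OC)cc(OC)c2)[C@@H](c2ccc(OC)cc2)O4)cc1 | intermediate
29 | target heptaphenol (CNP0325907.1) | Oc1ccc(C2=Cc3cc(O)cc4c3[C@H](c3cc(O)c5c(c32)O[C@@H](c2ccc(O)cc2)[C@@H]5c2cc(O)cc(O)c2)[C@@H](c2ccc(O)cc2)O4)cc1 | target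

**Totals**

Total step count: 10. Longest linear sequence: 9 steps (1, 2, 4, 5, 6, 7, 8, 9, 10).

**Steps most likely to fail**

1. Step 7. The alkoxide may attack sulfur or revert by retro‑aldol instead of displacing the sulfinyl group, or the facial selectivity at the carbanion may be poor. Fallback from 22: the same sulfinyl‑directed lithiation and addition to 15 is quenched cold and gives the aldol carbinol F1. Oxidation with m‑CPBA (CH2Cl2, 0 °C) gives the sulfone F2. KOt‑Bu in DMSO (25 → 60 °C) then closes the ring by the established ipso substitution of an aryl sulfonyl group by an alkoxide, with p‑toluenesulfinate leaving. The route is rejoined at 25.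

2. Step 5. The same ipso displacement may fail on ring A, or may lose chemoselectivity because a second sulfinyl group and an ortho chloride are present. Fallback from 7 (as its zinc reagent 13) and 8: Negishi coupling with an excess of 8 gives the bromo diarylmethane F3, which carries only the ring‑A sulfinyl group. Sulfinyl‑directed lithiation and addition to 15 with cold quench gives the carbinol F4. m‑CPBA gives the sulfone F5, and KOt‑Bu in DMSO closes the ring to the dihydrobenzofuran bromide F6. Br/Mg exchange (i‑PrMgCl·LiCl) and Andersen sulfinylation with 9 then install the ring‑B sulfinyl group, and the route is rejoined at 18.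

3. Step 9. Closure may take the 6‑exo‑dig course at the ring‑A‑bound alkyne carbon, or go through the other ortho carbon of ring B. Fallback from 27: hydration of the alkyne ((Ph3P)AuNTf2 cat., aqueous dioxane) at the anisyl‑bearing carbon gives the aryl benzyl ketone F7, in which only that carbon is electrophilic. Acid‑mediated Friedel–Crafts cyclodehydration (TsOH or Bi(OTf)3, toluene) then forms the seven‑membered ring and its alkene, and the route is rejoined at 28.

**Further compounds**

F1 | step 7 | aldol carbinol from 22 and 15 (free alcohol of 24) | COc1cc(Cl)c2c(c1)O[C@H](c1ccc(OC)cc1)[C@H]2c1cc(OC)c([C@H]([C@@H](O)c2ccc(OC)cc2)c2cc(OC)cc(OC)c2)c(c1)[S@](=O)c1ccc(C)cc1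
F2 | step 7 | sulfone of F1 | COc1cc(Cl)c2c(c1)O[C@H](c1ccc(OC)cc1)[C@H]2c1cc(OC)c([C@H]([C@@H](O)c2ccc(OC)cc2)c2cc(OC)cc(OC)c2)c(c1)S(=O)(=O)c1ccc(C)cc1
F3 | step 5 | 2‑(3‑bromo‑5‑methoxybenzyl)‑1‑chloro‑5‑methoxy‑3‑[(S)‑4‑methylbenzenesulfinyl]benzene | COc1cc(Cl)c(Cc2cc(OC)cc(Br)c2)c(c1)[S@@](=O)c1ccc(C)cc1
F4 | step 5 | aldol carbinol from F3 and 15 | O[C@H](c1ccc(OC)cc1)[C@H](c1c(Cl)cc(OC)cc1[S@@](=O)c1ccc(C)cc1)c1cc(OC)cc(Br)c1
F5 | step 5 | sulfone of F4 | O[C@H](c1ccc(OC)cc1)[C@H](c1c(Cl)cc(OC)cc1S(=O)(=O)c1ccc(C)cc1)c1cc(OC)cc(Br)c1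
F6 | step 5 | (2S,3S)‑3‑(3‑bromo‑5‑methoxyphenyl)‑4‑chloro‑6‑methoxy‑2‑(4‑methoxyphenyl)‑2,3‑dihydrobenzofuran | COc1cc(Cl)c2c(c1)O[C@H](c1ccc(OC)cc1)[C@H]2c1cc(OC)cc(Br)c1
F7 | step 9 | aryl benzyl ketone from hydration of 27 | COc1cc(CC(=O)c3ccc(OC)cc3)c2c(c1)O[C@H](c1ccc(OC)cc1)[C@H]2c1cc(OC)c2c(c1)O[C@@H](c1ccc(OC)cc1)[C@@H]2c1cc(OC)cc(OC)c1
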